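The quinone half is made last. Its ring carbons C1'(=O)–C2'(O)–C3'(Et)–C4'(=O) are the four carbons of a 3-alkoxy-4-ethylcyclobutenedione, so the 1',4'-naphthoquinone ring is cut at C4'–C4a' back to a 4-aryl-4-hydroxycyclobutenone. Heating opens this strained ring to an aryl vinylketene whose ketene carbon closes on the one free ortho carbon, which builds the second six-membered ring as its hydroquinone while the hindered C2–O–C2' ether, made earlier, is only carried along. The precursor bears the (R)-quinol ether of the trione half, with C3/C4 masked as an enediol dimethyl ether, and benzyl ethers on all six phenolic oxygens, chosen so that the final deprotection is a cold debenzylation.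

Key step: step 12

Assumption: primed locants belong to the quinone half (C2' carries the ether oxygen, C3' the ethyl group) and unprimed locants to the trione half; for the iodyl reagent of step 7 the enantiomer that gives the (R)-quinol is meant, and a first run shows which one that is.

Step 1
Reactants: 1 3-bromo-4,5-dihydroxybenzaldehyde
Product: 2 4,5-bis(benzyloxy)-3-bromobenzaldehyde
Conditions: BnBr (2.3 equiv), K2CO3, DMF, 60 °C
Reagents that add atoms: benzyl bromide, BrCc1ccccc1
Why: Williamson etherification of both phenoxides with a primary benzylic halide, to which the aldehyde and the aryl bromide are inert.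

Step 2
Reactants: 2 4,5-bis(benzyloxy)-3-bromobenzaldehyde
Product: 4 3,4-bis(benzyloxy)-5-bromophenol, via aryl formate 3 (not isolated)
Conditions: mCPBA, CH2Cl2, 0 °C → rt; then K2CO3 (cat.), MeOH, rt
Reagents that add atoms: 3-chloroperoxybenzoic acid, OOC(=O)c1cccc(Cl)c1
Why: Baeyer–Villiger oxidation in which the para-benzyloxy group makes the aryl group migrate in preference to hydride, followed by methanolysis of the formate.

Step 3
Reactants: 4 3,4-bis(benzyloxy)-5-bromophenol
Product: 5 1,2,5-tris(benzyloxy)-3-bromobenzene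
Conditions: BnBr (1.2 equiv), K2CO3, DMF, rt
Reagents that add atoms: benzyl bromide, BrCc1ccccc1
Why: Williamson etherification of the remaining phenol.

Step 4
Reactants: 6 dimethyl squarate; 7 ethylmagnesium bromide
Product: 9 3-ethyl-4-methoxycyclobut-3-ene-1,2-dione, via carbinol adduct 8 (not isolated)
Conditions: EtMgBr (1.05 equiv), THF, −78 °C; then conc. HCl, CH2Cl2, rt
Reagents that add atoms: none
Why: Grignard 1,2-addition to one squarate carbonyl, then acid-induced loss of methanol with allylic transposition, the standard mono-alkylation of a squarate ester.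

Step 5
Reactants: 5 1,2,5-tris(benzyloxy)-3-bromobenzene; 9 3-ethyl-4-methoxycyclobut-3-ene-1,2-dione
Product: 12 4-[2,3,5-tris(benzyloxy)phenyl]-2-ethyl-3,4-dimethoxycyclobut-2-en-1-one, via aryllithium 10 (not isolated), via lithium alkoxide 11 (not isolated)
Conditions: 5, n-BuLi, THF, −78 °C; add to 9, THF, −78 °C; then MeOTf, −78 → 0 °C
Reagents that add atoms: methyl trifluoromethanesulfonate, COS(=O)(=O)C(F)(F)F
Why: bromine–lithium exchange, 1,2-addition to the ketone-like carbonyl beside the methoxy-bearing carbon (the other carbonyl is a vinylogous ester) and O-methylation of the tertiary lithium alkoxide by the triflate, all kept cold so that the ortho-benzyloxy aryllithium does not rearrange.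

Step 6
Reactants: 12 4-[2,3,5-tris(benzyloxy)phenyl]-2-ethyl-3,4-dimethoxycyclobut-2-en-1-one
Product: 14 5,6,8-tris(benzyloxy)-2-ethyl-3,4-dimethoxynaphthalen-1-ol, via vinylketene 13 (not isolated)
Conditions: p-xylene (degassed), 138 °C, Ar; product used at once
Reagents that add atoms: none
Why: Moore rearrangement, in which conrotatory ring opening (methoxy outward, aryl inward), 6π closure onto the only free ortho carbon and tautomerisation give a 4-methoxy-1-naphthol whose C1 hydroxyl alone is free.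

Step 7
Reactants: 14 5,6,8-tris(benzyloxy)-2-ethyl-3,4-dimethoxynaphthalen-1-ol
Product: 15 (R)-5,6,8-tris(benzyloxy)-2-ethyl-2-hydroxy-3,4-dimethoxynaphthalen-1(2H)-one
Conditions: 2,2'-diiodyl-1,1'-binaphthyl (1.0 equiv of the enantiomer that gives (R)-15, made beforehand from the diiodide and DMDO, no excess oxidant), THF, −20 °C → rt; then H2O
Reagents that add atoms: 2,2'-diiodyl-1,1'-binaphthyl, O=I(=O)c1ccc2ccccc2c1-c1c(I(=O)=O)ccc2ccccc12 (axial configuration not shown)
Why: hydroxylative phenol dearomatisation by a chiral iodyl arene, in which the naphthol oxygen binds pentavalent iodine and an oxo ligand is passed intramolecularly to the only ortho carbon, C2, so that C4 is not reached, and the biaryl axis selects the face so that C2 is set as (R) under reagent control.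

Step 8
Reactants: 9 3-ethyl-4-methoxycyclobut-3-ene-1,2-dione
Product: 16 3-ethyl-4-hydroxycyclobut-3-ene-1,2-dione
Conditions: 2 M HCl, THF, 60 °C
Reagents that add atoms: water, O
Why: acid hydrolysis of a vinylogous methyl ester by addition–elimination at the methoxy-bearing carbon.

Step 9
Reactants: 16 3-ethyl-4-hydroxycyclobut-3-ene-1,2-dione
Product: 17 3-chloro-4-ethylcyclobut-3-ene-1,2-dione
Conditions: (COCl)2 (1.2 equiv), DMF (cat.), CH2Cl2, 0 °C → rt; used freshly
Reagents that add atoms: oxalyl chloride, O=C(Cl)C(Cl)=O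
Why: the vinylogous carboxylic acid is converted into its vinylogous acid chloride by Vilsmeier-type activation, as a carboxylic acid would be.

Step 10
Reactants: 15 (R)-5,6,8-tris(benzyloxy)-2-ethyl-2-hydroxy-3,4-dimethoxynaphthalen-1(2H)-one; 17 3-chloro-4-ethylcyclobut-3-ene-1,2-dione
Product: 19 3-ethyl-4-{[(2R)-5,6,8-tris(benzyloxy)-2-ethyl-3,4-dimethoxy-1-oxo-1,2-dihydronaphthalen-2-yl]oxy}cyclobut-3-ene-1,2-dione, via lithium alkoxide 18 (not isolated)
Conditions: LiN(SiMe3)2 (1.05 equiv), THF, −78 °C; then 17 (1.3 equiv), −78 → −20 °C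
Reagents that add atoms: none
Why: addition–elimination of the tertiary alkoxide at the chlorine-bearing carbon of a vinylogous acid chloride; the ketol has no enolisable hydrogen and the cold, short-lived lithium alkoxide should not undergo an α-ketol shift, so C2 keeps its configuration.

Step 11
Reactants: 19 3-ethyl-4-{[(2R)-5,6,8-tris(benzyloxy)-2-ethyl-3,4-dimethoxy-1-oxo-1,2-dihydronaphthalen-2-yl]oxy}cyclobut-3-ene-1,2-dione; 5 1,2,5-tris(benzyloxy)-3-bromobenzene
Product: 22 4-[2,3,5-tris(benzyloxy)phenyl]-2-ethyl-4-hydroxy-3-{[(2R)-5,6,8-tris(benzyloxy)-2-ethyl-3,4-dimethoxy-1-oxo-1,2-dihydronaphthalen-2-yl]oxy}cyclobut-2-en-1-one, via arylmagnesium bromide 20 (not isolated), via magnesium alkoxide 21 (not isolated)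
Conditions: 5 (1.05 equiv), Mg turnings (iodine-activated), THF, 40 °C, titrate; add slowly to 19, THF, −78 → −40 °C; then AcOH, −78 °C
Reagents that add atoms: none
Why: direct magnesium insertion into the aryl bromide gives a Grignard reagent that is less basic than the lithium reagent towards the ethyl CH2 and the quinol ether linkage, and its 1,2-addition should go to the most electrophilic carbonyl, the cyclobutenedione carbonyl beside the alkoxy-bearing carbon, since the other ring carbonyl is a vinylogous ester and the naphthalenone C1 ketone is a hindered, electron-rich aryl ketone; the new carbinol centre forms as both epimers, which is of no consequence.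

Step 12
Reactants: 22 4-[2,3,5-tris(benzyloxy)phenyl]-2-ethyl-4-hydroxy-3-{[(2R)-5,6,8-tris(benzyloxy)-2-ethyl-3,4-dimethoxy-1-oxo-1,2-dihydronaphthalen-2-yl]oxy}cyclobut-2-en-1-one
Product: 24 (2R)-5,6,8-tris(benzyloxy)-2-{[5,7,8-tris(benzyloxy)-3-ethyl-1,4-dihydroxynaphthalen-2-yl]oxy}-2-ethyl-3,4-dimethoxynaphthalen-1(2H)-one, via vinylketene 23 (not isolated)
Conditions: toluene (degassed, 0.01 M), 110 °C, Ar; crude product taken on under argon
Reagents that add atoms: none
Why: Thermal conrotatory 4π ring opening of the cyclobutenone breaks C1'–C4' with the hydroxyl turning outward and the aryl group inward, so that (Z)-vinylketene 23 has its ketene carbon C4' next to the arene; this is the Moore rearrangement of 4-aryl-4-hydroxycyclobutenones, driven by release of ring strain. The ring is closed by a thermal disrotatory 6π electrocyclisation in which C4' bonds to the ortho carbon C4a', and enolisation of the resulting dienone gives the aromatic 1',4'-diol. No stereocentre is formed: the carbinol centre is destroyed, so both epimers of 22 converge, and the quaternary C2 is not involved. The selectivity needed is regiochemical and is fixed beforehand, because the aryl ring has a single unsubstituted ortho position and already sits on C1', which places the C7' and C8' oxygens beside C1'. Neutral conditions spare the tertiary ether, the enediol diether and the benzyl ethers, and high dilution should suppress ketene dimerisation.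

Step 13
Reactants: 24 (2R)-5,6,8-tris(benzyloxy)-2-{[5,7,8-tris(benzyloxy)-3-ethyl-1,4-dihydroxynaphthalen-2-yl]oxy}-2-ethyl-3,4-dimethoxynaphthalen-1(2H)-one
Product: 25 5,7,8-tris(benzyloxy)-3-ethyl-2-{[(2R)-5,6,8-tris(benzyloxy)-2-ethyl-3,4-dimethoxy-1-oxo-1,2-dihydronaphthalen-2-yl]oxy}naphthalene-1,4-dione
Conditions: Ag2O (2 equiv), MgSO4, CH2Cl2, rt
Reagents that add atoms: none
Why: two-electron oxidation of a 1,4-hydroquinone to the quinone by Ag2O under neutral conditions that leave enol ethers and benzyl ethers untouched.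

Step 14
Reactants: 25 5,7,8-tris(benzyloxy)-3-ethyl-2-{[(2R)-5,6,8-tris(benzyloxy)-2-ethyl-3,4-dimethoxy-1-oxo-1,2-dihydronaphthalen-2-yl]oxy}naphthalene-1,4-dione
Product: 27 (2S)-5,6,8-tris(benzyloxy)-2-{[5,7,8-tris(benzyloxy)-3-ethyl-1,4-dioxo-1,4-dihydronaphthalen-2-yl]oxy}-2-ethylnaphthalene-1,3,4(2H)-trione, via dimethoxy epoxide 26 (not isolated)
Conditions: DMDO (1.2 equiv), acetone/CH2Cl2, −40 → 0 °C; then 1 M HCl, THF, rt
Reagents that add atoms: dimethyldioxirane, CC1(C)OO1; water, O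
Why: electrophilic epoxidation of the only electron-rich alkene (the C3=C4 enediol diether; the quinone alkene is electron-poor), then acid hydrolysis of the 1,2-dimethoxy epoxide with loss of two methanol to the C3/C4 diketone; C2 is untouched and is now called (S) only because C3 outranks C1.

Step 15
Reactants: 27 (2S)-5,6,8-tris(benzyloxy)-2-{[5,7,8-tris(benzyloxy)-3-ethyl-1,4-dioxo-1,4-dihydronaphthalen-2-yl]oxy}-2-ethylnaphthalene-1,3,4(2H)-trione
Product: 28 (2S)-2-ethyl-2-[(3-ethyl-5,7,8-trihydroxy-1,4-dioxo-1,4-dihydronaphthalen-2-yl)oxy]-5,6,8-trihydroxynaphthalene-1,3,4(2H)-trione (CNP0325426.1)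
Conditions: BCl3 (12 equiv), pentamethylbenzene (18 equiv), CH2Cl2, −78 °C; then ice/dilute HCl work-up
Reagents that add atoms: none
Why: Lewis-acid debenzylation of aryl benzyl ethers with a non-basic cation scavenger, at a temperature where neither the ether bridge (C2 lies between two carbonyls and cannot ionise) nor the trione should be attacked.

Compound list
1 | 3-bromo-4,5-dihydroxybenzaldehyde | O=Cc1cc(O)c(O)c(Br)c1 | starting material
2 | 4,5-bis(benzyloxy)-3-bromobenzaldehyde | O=Cc1cc(OCc2ccccc2)c(OCc2ccccc2)c(Br)c1 | intermediate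
3 | 3,4-bis(benzyloxy)-5-bromophenyl formate (not isolated) | O=COc1cc(OCc2ccccc2)c(OCc2ccccc2)c(Br)c1 | intermediate
4 | 3,4-bis(benzyloxy)-5-bromophenol | Oc1cc(OCc2ccccc2)c(OCc2ccccc2)c(Br)c1 | intermediate
5 | 1,2,5-tris(benzyloxy)-3-bromobenzene | Brc1cc(OCc2ccccc2)cc(OCc2ccccc2)c1OCc1ccccc1 | intermediate
6 | dimethyl squarate (3,4-dimethoxycyclobut-3-ene-1,2-dione) | COC1=C(OC)C(=O)C1=O | starting material
7 | ethylmagnesium bromide | CC[Mg]Br | starting material
8 | 4-ethyl-4-hydroxy-2,3-dimethoxycyclobut-2-en-1-one (racemic; bromomagnesium alkoxide until acid is added; not isolated) | CCC1(O)C(OC)=C(OC)C1=O | intermediate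
9 | 3-ethyl-4-methoxycyclobut-3-ene-1,2-dione | CCC1=C(OC)C(=O)C1=O | intermediate
10 | 2,3,5-tris(benzyloxy)phenyllithium (not isolated) | [Li]c1cc(OCc2ccccc2)cc(OCc2ccccc2)c1OCc1ccccc1 | intermediate
11 | lithium 1-[2,3,5-tris(benzyloxy)phenyl]-3-ethyl-2-methoxy-4-oxocyclobut-2-en-1-olate (racemic; not isolated) | CCC1=C(OC)C(O[Li])(c2cc(OCc3ccccc3)cc(OCc3ccccc3)c2OCc2ccccc2)C1=O | intermediate
12 | 4-[2,3,5-tris(benzyloxy)phenyl]-2-ethyl-3,4-dimethoxycyclobut-2-en-1-one (racemic) | CCC1=C(OC)C(OC)(c2cc(OCc3ccccc3)cc(OCc3ccccc3)c2OCc2ccccc2)C1=O | intermediate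
13 | (3Z)-2-ethyl-3,4-dimethoxy-4-[2,3,5-tris(benzyloxy)phenyl]buta-1,3-dien-1-one (vinylketene; not isolated) | CCC(=C=O)/C(OC)=C(OC)\c1cc(OCc2ccccc2)cc(OCc2ccccc2)c1OCc1ccccc1 | intermediate
14 | 5,6,8-tris(benzyloxy)-2-ethyl-3,4-dimethoxynaphthalen-1-ol | CCc1c(OC)c(OC)c2c(OCc3ccccc3)c(OCc3ccccc3)cc(OCc3ccccc3)c2c1O | intermediate
15 | (R)-5,6,8-tris(benzyloxy)-2-ethyl-2-hydroxy-3,4-dimethoxynaphthalen-1(2H)-one | O[C@]1(CC)C(OC)=C(OC)c2c(OCc3ccccc3)c(OCc3ccccc3)cc(OCc3ccccc3)c2C1=O | intermediate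
16 | 3-ethyl-4-hydroxycyclobut-3-ene-1,2-dione | CCC1=C(O)C(=O)C1=O | intermediate
17 | 3-chloro-4-ethylcyclobut-3-ene-1,2-dione | CCC1=C(Cl)C(=O)C1=O | intermediate
18 | lithium alkoxide of 15 (not isolated) | [Li]O[C@]1(CC)C(OC)=C(OC)c2c(OCc3ccccc3)c(OCc3ccccc3)cc(OCc3ccccc3)c2C1=O | intermediate
19 | 3-ethyl-4-{[(2R)-5,6,8-tris(benzyloxy)-2-ethyl-3,4-dimethoxy-1-oxo-1,2-dihydronaphthalen-2-yl]oxy}cyclobut-3-ene-1,2-dione | CCC1=C(O[C@]2(CC)C(OC)=C(OC)c3c(OCc4ccccc4)c(OCc4ccccc4)cc(OCc4ccccc4)c3C2=O)C(=O)C1=O | intermediate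
20 | 2,3,5-tris(benzyloxy)phenylmagnesium bromide (not isolated) | Br[Mg]c1cc(OCc2ccccc2)cc(OCc2ccccc2)c1OCc1ccccc1 | intermediate
21 | bromomagnesium alkoxide of 22 (both carbinol epimers; not isolated) | CCC1=C(O[C@]2(CC)C(OC)=C(OC)c3c(OCc4ccccc4)c(OCc4ccccc4)cc(OCc4ccccc4)c3C2=O)C(O[Mg]Br)(c2cc(OCc3ccccc3)cc(OCc3ccccc3)c2OCc2ccccc2)C1=O | intermediate
22 | 4-[2,3,5-tris(benzyloxy)phenyl]-2-ethyl-4-hydroxy-3-{[(2R)-5,6,8-tris(benzyloxy)-2-ethyl-3,4-dimethoxy-1-oxo-1,2-dihydronaphthalen-2-yl]oxy}cyclobut-2-en-1-one (both carbinol epimers) | CCC1=C(O[C@]2(CC)C(OC)=C(OC)c3c(OCc4ccccc4)c(OCc4ccccc4)cc(OCc4ccccc4)c3C2=O)C(O)(c2cc(OCc3ccccc3)cc(OCc3ccccc3)c2OCc2ccccc2)C1=O | intermediate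
23 | (3Z)-2-ethyl-4-hydroxy-3-{[(2R)-5,6,8-tris(benzyloxy)-2-ethyl-3,4-dimethoxy-1-oxo-1,2-dihydronaphthalen-2-yl]oxy}-4-[2,3,5-tris(benzyloxy)phenyl]buta-1,3-dien-1-one (vinylketene; not isolated) | CCC(=C=O)/C(O[C@]1(CC)C(OC)=C(OC)c2c(OCc3ccccc3)c(OCc3ccccc3)cc(OCc3ccccc3)c2C1=O)=C(O)\c1cc(OCc2ccccc2)cc(OCc2ccccc2)c1OCc1ccccc1 | intermediate
24 | (2R)-5,6,8-tris(benzyloxy)-2-{[5,7,8-tris(benzyloxy)-3-ethyl-1,4-dihydroxynaphthalen-2-yl]oxy}-2-ethyl-3,4-dimethoxynaphthalen-1(2H)-one | CCc1c(O[C@]2(CC)C(OC)=C(OC)c3c(OCc4ccccc4)c(OCc4ccccc4)cc(OCc4ccccc4)c3C2=O)c(O)c2c(OCc3ccccc3)c(OCc3ccccc3)cc(OCc3ccccc3)c2c1O | intermediate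
25 | 5,7,8-tris(benzyloxy)-3-ethyl-2-{[(2R)-5,6,8-tris(benzyloxy)-2-ethyl-3,4-dimethoxy-1-oxo-1,2-dihydronaphthalen-2-yl]oxy}naphthalene-1,4-dione | CCC1=C(O[C@]2(CC)C(OC)=C(OC)c3c(OCc4ccccc4)c(OCc4ccccc4)cc(OCc4ccccc4)c3C2=O)C(=O)c2c(OCc3ccccc3)c(OCc3ccccc3)cc(OCc3ccccc3)c2C1=O | intermediate
26 | C3–C4 epoxide of 25 (3,4-dimethoxy-3,4-epoxide, mixture of epoxide diastereomers, C2 unchanged; not isolated) | CCC1=C(O[C@]2(CC)C5(OC)OC5(OC)c3c(OCc4ccccc4)c(OCc4ccccc4)cc(OCc4ccccc4)c3C2=O)C(=O)c2c(OCc3ccccc3)c(OCc3ccccc3)cc(OCc3ccccc3)c2C1=O | intermediate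
27 | (2S)-5,6,8-tris(benzyloxy)-2-{[5,7,8-tris(benzyloxy)-3-ethyl-1,4-dioxo-1,4-dihydronaphthalen-2-yl]oxy}-2-ethylnaphthalene-1,3,4(2H)-trione | CCC1=C(O[C@]2(CC)C(=O)C(=O)c3c(OCc4ccccc4)c(OCc4ccccc4)cc(OCc4ccccc4)c3C2=O)C(=O)c2c(OCc3ccccc3)c(OCc3ccccc3)cc(OCc3ccccc3)c2C1=O | intermediate
28 | (2S)-2-ethyl-2-[(3-ethyl-5,7,8-trihydroxy-1,4-dioxo-1,4-dihydronaphthalen-2-yl)oxy]-5,6,8-trihydroxynaphthalene-1,3,4(2H)-trione (CNP0325426.1) | CCC1=C(O[C@]2(CC)C(=O)C(=O)c3c(O)c(O)cc(O)c3C2=O)C(=O)c2c(O)c(O)cc(O)c2C1=O | target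

Total steps: 15. Longest linear sequence: 12 steps (1 → 2 → 4 → 5 → 12 → 14 → 15 → 19 → 22 → 24 → 25 → 27 → 28; steps 1, 2, 3, 5, 6, 7, 10, 11, 12, 13, 14, 15).

Steps most likely to fail

Step 12. At the temperature needed for ring opening, the allyl vinyl ether embedded in 22 (C3'=C2'–O–C2–C3=C4) may undergo a [3,3] shift, or the ketene may be intercepted before it closes. The fallback sets out from lithium alkoxide 11 and from 15 and comes back at 25; it makes the quinone ring first on the unhindered methoxy compound and the ether afterwards, and so also bypasses steps 10 and 11. Alkoxide 11, formed as in step 5, is quenched with acetic acid in place of methyl triflate to give 4-[2,3,5-tris(benzyloxy)phenyl]-2-ethyl-4-hydroxy-3-methoxycyclobut-2-en-1-one F1. Heating F1 in toluene should give 5,7,8-tris(benzyloxy)-3-ethyl-2-methoxynaphthalene-1,4-diol F2, which Ag2O oxidises to 5,7,8-tris(benzyloxy)-3-ethyl-2-methoxynaphthalene-1,4-dione F3. LiOH in aqueous THF, followed by dilute HCl, hydrolyses the vinylogous ester to 5,7,8-tris(benzyloxy)-3-ethyl-2-hydroxynaphthalene-1,4-dione F4, and oxalyl chloride with catalytic DMF converts it into 5,7,8-tris(benzyloxy)-2-chloro-3-ethylnaphthalene-1,4-dione F5. Compound 15 is deprotonated with LiN(SiMe3)2 as in step 10, and the resulting alkoxide 18 displaces chloride from F5 by addition–elimination to give 25.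

Step 7. The oxygen transfer may show poor facial selectivity, or oxidation may occur at C4 with loss of methanol towards the para-quinone. The fallback sets out from 14 and comes back at 15. The naphthol is hydroxylated without stereocontrol by stabilised 2-iodoxybenzoic acid in THF, which keeps the ortho-directed oxygen delivery, to give racemic 5,6,8-tris(benzyloxy)-2-ethyl-2-hydroxy-3,4-dimethoxynaphthalen-1(2H)-one F6. The enantiomers are separated by preparative chromatography on a polysaccharide carbamate chiral stationary phase; the (R)-enantiomer is 15.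

Step 10. The hindered alkoxide may be acylated too slowly, or may ring-contract by an α-ketol shift before it is trapped. The fallback sets out from 15 and comes back at 19, and avoids a preformed metal alkoxide. Compound 15 is silylated with 1-(trimethylsilyl)imidazole in CH2Cl2 to (R)-5,6,8-tris(benzyloxy)-2-ethyl-3,4-dimethoxy-2-(trimethylsilyloxy)naphthalen-1(2H)-one F7. F7 is then treated with tetrabutylammonium difluorotriphenylsilicate in the presence of 17, so that the alkoxide is released only in the presence of the electrophile and is acylated as it forms, giving 19.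

Further compounds
F1 | step 12 | 4-[2,3,5-tris(benzyloxy)phenyl]-2-ethyl-4-hydroxy-3-methoxycyclobut-2-en-1-one (racemic) | CCC1=C(OC)C(O)(c2cc(OCc3ccccc3)cc(OCc3ccccc3)c2OCc2ccccc2)C1=O
F2 | step 12 | 5,7,8-tris(benzyloxy)-3-ethyl-2-methoxynaphthalene-1,4-diol | CCc1c(OC)c(O)c2c(OCc3ccccc3)c(OCc3ccccc3)cc(OCc3ccccc3)c2c1O
F3 | step 12 | 5,7,8-tris(benzyloxy)-3-ethyl-2-methoxynaphthalene-1,4-dione | CCC1=C(OC)C(=O)c2c(OCc3ccccc3)c(OCc3ccccc3)cc(OCc3ccccc3)c2C1=O
F4 | step 12 | 5,7,8-tris(benzyloxy)-3-ethyl-2-hydroxynaphthalene-1,4-dione | CCC1=C(O)C(=O)c2c(OCc3ccccc3)c(OCc3ccccc3)cc(OCc3ccccc3)c2C1=O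
F5 | step 12 | 5,7,8-tris(benzyloxy)-2-chloro-3-ethylnaphthalene-1,4-dione | CCC1=C(Cl)C(=O)c2c(OCc3ccccc3)c(OCc3ccccc3)cc(OCc3ccccc3)c2C1=O
F6 | step 7 | racemic 5,6,8-tris(benzyloxy)-2-ethyl-2-hydroxy-3,4-dimethoxynaphthalen-1(2H)-one | OC1(CC)C(OC)=C(OC)c2c(OCc3ccccc3)c(OCc3ccccc3)cc(OCc3ccccc3)c2C1=O
F7 | step 10 | (R)-5,6,8-tris(benzyloxy)-2-ethyl-3,4-dimethoxy-2-(trimethylsilyloxy)naphthalen-1(2H)-one | C[Si](C)(C)O[C@]1(CC)C(OC)=C(OC)c2c(OCc3ccccc3)c(OCc3ccccc3)cc(OCc3ccccc3)c2C1=O
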